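**Retrosynthetic overview**
- Late stage: the C11 hydroxyl and the C6=C7 bond arise together from a C7=C11 isopropylidene enone by a singlet-oxygen ene reaction. Before that, the O3 angelate and O4 acetate are placed on a 3α,4α-diol made by α-face osmylation of a C3=C4 alkene.
- Middle stage: the isopropylidene comes from an acetone aldol condensation at C7 of the C8 ketone. The C4 methyl and C3=C4 come from a C4 ketone (kinetic enol triflate, methyl coupling) after C5 has been turned from cis to trans.
- Feature used: in ring B the C8 oxygen lies para to C5. C5 is flanked by C4, which can be a ketone, and by the methyl-bearing quaternary C10. Cutting C5–C10 and C6–C7 therefore opens both rings to one chain: vinyl ketone C6=C5–C4(=O), linked through C3–C2–C1 to the 2-silyloxydiene C10(Me)=C9–C8(OSi)=C7.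
- Ring order: rings A and B close in one operation, an enantioselective acid-catalysed intramolecular Diels–Alder reaction (ring B is the cycloaddition ring, ring A the tether ring). The C8=C9 silyl enol ether so formed masks C8 while C4 is elaborated.
- The trienone is assembled in six steps from 5-hexyn-1-ol, AlMe3, acetyl chloride and vinylmagnesium bromide.

Key step: step 7

Remark: eudesmane numbering is used throughout (C4 next to the ring-fusion CH C5, C10 the methyl-bearing fusion carbon, C8 the ring B carbonyl) and β is the face of the C10 methyl; the sense of induction in step 7 cannot be read safely from existing binding models, so whichever of the two equally accessible antipodes of the catalyst gives the 10R series is used.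

Step 1
Reactants: 1 5-hexyn-1-ol; 2 acetyl chloride
Product: 4 (E)-5-methyl-7-oxooct-5-en-1-yl acetate, via alkenyldimethylalane 3 (not isolated)
Conditions: AlMe3 (3 equiv), Cp2ZrCl2 (0.25 equiv), CH2Cl2, 0 °C to rt; excess AlMe3 removed in vacuo; AcCl (3 equiv), CH2Cl2, −30 to 0 °C; cold 1 M HCl
Reagents that add atoms: trimethylaluminium C[Al](C)C; acetyl chloride CC(=O)Cl
Why: Zirconium-catalysed Negishi carboalumination adds Me and Al syn across the terminal alkyne with Al at the terminus, ipso-acylation of the alkenyl–Al bond goes with retention to give the (E)-enone, and the aluminium alkoxide is O-acetylated in the same flask, which supplies a protecting group that can later be removed without acid or fluoride.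

Step 2
Reactants: 4 (E)-5-methyl-7-oxooct-5-en-1-yl acetate
Product: 5 (E)-7-[(tert-butyldimethylsilyl)oxy]-5-methylocta-5,7-dien-1-yl acetate
Conditions: TBSOTf (1.2 equiv), Et3N (2 equiv), CH2Cl2, −78 to 0 °C
Reagents that add atoms: tert-butyldimethylsilyl triflate CC(C)(C)[Si](C)(C)OS(=O)(=O)C(F)(F)F
Why: Soft enolisation (O-silylation of the ketone, then removal of the most accessible α'-methyl proton by the amine) gives the cross-conjugated 2-silyloxydiene, leaves the C=C geometry unchanged and does not enolise the far less reactive acetate.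

Step 3
Reactants: 5 (E)-7-[(tert-butyldimethylsilyl)oxy]-5-methylocta-5,7-dien-1-yl acetate
Product: 6 (E)-7-[(tert-butyldimethylsilyl)oxy]-5-methylocta-5,7-dien-1-ol
Conditions: iBu2AlH (2.2 equiv), CH2Cl2, −78 °C; aq potassium sodium tartrate
Reagents that add atoms: none
Why: Reductive ester cleavage by the aluminium hydride frees the primary alcohol under conditions free of acid and fluoride, to which a silyl dienol ether is inert.

Step 4
Reactants: 6 (E)-7-[(tert-butyldimethylsilyl)oxy]-5-methylocta-5,7-dien-1-ol
Product: 7 (E)-7-[(tert-butyldimethylsilyl)oxy]-5-methylocta-5,7-dienal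
Conditions: Dess–Martin periodinane (1.2 equiv), pyridine (5 equiv), CH2Cl2, 0 °C
Reagents that add atoms: none
Why: Dess–Martin oxidation stops at the aldehyde, and the pyridine buffer takes up the acetic acid that would otherwise hydrolyse the dienol ether.

Step 5
Reactants: 7 (E)-7-[(tert-butyldimethylsilyl)oxy]-5-methylocta-5,7-dienal; 8 vinylmagnesium bromide
Product: 9 (E)-9-[(tert-butyldimethylsilyl)oxy]-7-methyldeca-1,7,9-trien-3-ol
Conditions: CH2=CHMgBr (1.2 equiv), THF, −78 °C; pH 7 phosphate buffer
Reagents that add atoms: vinylmagnesium bromide C=C[Mg]Br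
Why: Grignard 1,2-addition to the aldehyde does not touch the silyl dienol ether, and the carbinol centre forms as a racemate, which is immaterial because step 6 removes it.

Step 6
Reactants: 9 (E)-9-[(tert-butyldimethylsilyl)oxy]-7-methyldeca-1,7,9-trien-3-ol
Product: 10 (E)-9-[(tert-butyldimethylsilyl)oxy]-7-methyldeca-1,7,9-trien-3-one
Conditions: Dess–Martin periodinane (1.3 equiv), pyridine (5 equiv), CH2Cl2, 0 °C; cold filtration through Et3N-deactivated silica, used at once
Reagents that add atoms: none
Why: Buffered Dess–Martin oxidation is the usual mild way from a 1-alken-3-ol to a vinyl ketone, and making the dienophile last and keeping it cold limits polymerisation and uncatalysed cyclisation.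

Step 7
Reactants: 10 (E)-9-[(tert-butyldimethylsilyl)oxy]-7-methyldeca-1,7,9-trien-3-one
Product: 11 (4aR,8aS)-6-[(tert-butyldimethylsilyl)oxy]-4a-methyl-3,4,4a,7,8,8a-hexahydronaphthalen-1(2H)-one
Conditions: 3,3-diphenyl-1-(2-methylphenyl)tetrahydro-1H,3H-pyrrolo[1,2-c][1,3,2]oxazaborole (20 mol%, antipode giving 4aR,8aS), HNTf2 (18 mol%), CH2Cl2, 0.01 M, −78 to −40 °C; Et3N quench at −78 °C
Reagents that add atoms: none
Why: Proposed new method: the boron of the N-protonated oxazaborolidine binds the C4 carbonyl oxygen and makes the vinyl ketone electrophilic enough for a concerted, asynchronous normal-demand [4+2] cycloaddition at low temperature, in which the enol-ether CH2 (C7) runs ahead in bonding to the β-carbon C6 and C5 then closes onto the methyl-bearing C10. The closest known reaction types are the thermal and achiral Lewis-acid-promoted type 1 intramolecular Diels–Alder reactions of 1,7,9-decatrien-3-ones, the cationic-oxazaborolidine and chiral Brønsted-acid Diels–Alder reactions of alkyl vinyl ketones with 2-silyloxydienes, and oxazaborolidine-catalysed transannular Diels–Alder reactions of macrocyclic enones, whereas an enantioselective cyclisation of an acyclic trienone with the carbonyl inside the tether has not been shown. Ring B closes as the six-membered ring of the cycloaddition itself and ring A as the fused six-membered ring spanned by the four tether atoms C4, C3, C2 and C1, the bridged mode being out of reach for so short a tether. C10 is controlled by the catalyst, whose aryl groups leave one face of the bound C5=C6 bond open, and since the (E)-geometry of C10=C9 and the tether tie the diene face to the dienophile face this single choice fixes the quaternary centre; C5 is controlled by the carbonyl-endo transition state with a boat-like tether that Lewis-acid-bound decatrienones prefer, which puts H5 on the face of the C10 methyl (cis fusion, corrected in step 8). The step needs enantioface selectivity, which rests on the catalyst alone and is uncertain because the tether holds the enone s-cis, outside the usual binding model, whereas orientation is secured twice by the substrate (tether length, and the C8 silyloxy group ending para to the C5 acyl group). The Z-disposed methyl on the diene terminus slows the uncatalysed background reaction, and the slight deficit of HNTf2, high dilution and the amine quench protect the acid-labile dienol ether and the silyl enol ether of the product.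

Step 8
Reactants: 11 (4aR,8aS)-6-[(tert-butyldimethylsilyl)oxy]-4a-methyl-3,4,4a,7,8,8a-hexahydronaphthalen-1(2H)-one
Product: 12 (4aR,8aR)-6-[(tert-butyldimethylsilyl)oxy]-4a-methyl-3,4,4a,7,8,8a-hexahydronaphthalen-1(2H)-one
Conditions: DBU (0.3 equiv), toluene, 40 °C, to equilibrium; chromatography, recovered 11 resubmitted
Reagents that add atoms: none
Why: Base-mediated epimerisation through the C4,C5-enolate (thermodynamic control) can invert only C5 because C10 is quaternary; the trans-fused ketone, with the C4 acyl carbon equatorial on ring B, should be the more stable partner, although the angular methyl keeps the margin moderate, hence the recycling, and the amidine leaves the TBS enol ether alone.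

Step 9
Reactants: 12 (4aR,8aR)-6-[(tert-butyldimethylsilyl)oxy]-4a-methyl-3,4,4a,7,8,8a-hexahydronaphthalen-1(2H)-one
Product: 14 (4aR,8aR)-6-[(tert-butyldimethylsilyl)oxy]-4a-methyl-3,4,4a,7,8,8a-hexahydronaphthalen-1-yl trifluoromethanesulfonate, via lithium enolate 13 (not isolated)
Conditions: LiN(iPr)2 (1.1 equiv), THF, −78 °C; N-(5-chloropyridin-2-yl)bis(trifluoromethanesulfonimide) (1.2 equiv), −78 to −20 °C
Reagents that add atoms: N-(5-chloropyridin-2-yl)bis(trifluoromethanesulfonimide) O=S(=O)(N(c1ccc(Cl)cn1)S(=O)(=O)C(F)(F)F)C(F)(F)F; lithium diisopropylamide CC(C)[N-]C(C)C.[Li+] (lithium of 13 only)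
Why: Kinetic enol triflate formation, in which the hindered amide removes the less substituted C3–H rather than the tertiary C5–H so that the trans fusion is untouched, and the C8 silyl enol ether is inert and makes a separate ketal unnecessary.

Step 10
Reactants: 14 (4aR,8aR)-6-[(tert-butyldimethylsilyl)oxy]-4a-methyl-3,4,4a,7,8,8a-hexahydronaphthalen-1-yl trifluoromethanesulfonate
Product: 15 8-[(tert-butyldimethylsilyl)oxy]-11,12,13-trinoreudesma-3,8-diene (5α-H 10β-methyl)
Conditions: MeMgBr (1.5 equiv), Fe(acac)3 (5 mol%), THF/NMP, −30 to 0 °C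
Reagents that add atoms: methylmagnesium bromide C[Mg]Br
Why: Iron-catalysed Kumada-type cross-coupling of an alkenyl triflate with a methyl Grignard reagent replaces the C4 triflate by the C4 methyl with the double bond held at C3=C4, and neither the silyl enol ether nor a stereocentre takes part.

Step 11
Reactants: 15 8-[(tert-butyldimethylsilyl)oxy]-11,12,13-trinoreudesma-3,8-diene (5α-H 10β-methyl)
Product: 16 (4aR,8aR)-5,8a-dimethyl-3,4,4a,7,8,8a-hexahydronaphthalen-2(1H)-one
Conditions: 1 M aq HCl, THF, 0 °C to rt
Reagents that add atoms: none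
Why: Acid hydrolysis of the silyl enol ether (protonation at C9, loss of silanol) uncovers the C8 ketone as the only carbonyl group in the molecule, so two ketones never have to be told apart, and the dilute acid does not move the trisubstituted C3=C4 bond.

Step 12
Reactants: 16 (4aR,8aR)-5,8a-dimethyl-3,4,4a,7,8,8a-hexahydronaphthalen-2(1H)-one; 17 acetone
Product: 20 11-hydroxyeudesm-3-en-8-one (7β side chain), via lithium enolate 18 (not isolated), via chlorozinc enolate 19 (not isolated)
Conditions: LiN(iPr)2 (1.1 equiv), THF, −78 °C; ZnCl2 (1.2 equiv); acetone (3 equiv), −78 to −40 °C; aqueous quench at −40 °C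
Reagents that add atoms: acetone CC(C)=O; lithium diisopropylamide CC(C)[N-]C(C)C.[Li+] (lithium of 18 only); zinc chloride Cl[Zn]Cl (in 19 only)
Why: Directed aldol addition, in which kinetic deprotonation takes C7 rather than the neopentyl C9, zinc holds the aldolate as a chelate against retro-aldol cleavage and proton transfer from acetone, and the new C7 centre (side chain expected equatorial, β) is of no consequence because step 13 erases it.

Step 13
Reactants: 20 11-hydroxyeudesm-3-en-8-one (7β side chain)
Product: 22 eudesma-3,7(11)-dien-8-one (5α-H 10β-methyl), via tertiary mesylate 21 (not isolated)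
Conditions: MsCl (3 equiv), Et3N (6 equiv), CH2Cl2, 0 °C; then DBU (3 equiv), rt
Reagents that add atoms: methanesulfonyl chloride CS(=O)(=O)Cl (in 21 only)
Why: Mesylation of the tertiary aldol hydroxyl by way of sulfene and E1cB elimination across C7–C11, with DBU also drawing any isopropenyl isomer into conjugation, give the tetrasubstituted s-cis enone without touching a stereocentre.

Step 14
Reactants: 22 eudesma-3,7(11)-dien-8-one (5α-H 10β-methyl)
Product: 23 3α,4α-dihydroxyeudesm-7(11)-en-8-one
Conditions: OsO4 (5 mol%), NMO (1.5 equiv), MeSO2NH2 (1 equiv), acetone/H2O, 0 °C to rt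
Reagents that add atoms: N-methylmorpholine N-oxide C[N+]1([O-])CCOCC1; water O; osmium tetroxide O=[Os](=O)(=O)=O (oxygen carrier)
Why: Upjohn dihydroxylation, in which OsO4 picks the electron-rich trisubstituted C3=C4 bond over the electron-poor tetrasubstituted C7=C11 bond and adds suprafacially from the α face, away from the axial C10 methyl that is 1,3-related to C4, so that C3 (R, axial α-OH) and C4 (S, equatorial α-OH, β-methyl) are set together.

Step 15
Reactants: 23 3α,4α-dihydroxyeudesm-7(11)-en-8-one; 24 angelic acid
Product: 26 3α-angeloyloxy-4α-hydroxyeudesm-7(11)-en-8-one, via mixed anhydride 25 (not isolated)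
Conditions: angelic acid (3 equiv), 2,4,6-Cl3C6H2COCl (3 equiv), Et3N (3.5 equiv), toluene, rt; then 23, 80 °C
Reagents that add atoms: angelic acid C/C=C(/C)C(=O)O; 2,4,6-trichlorobenzoyl chloride O=C(Cl)c1c(Cl)cc(Cl)cc1Cl (in 25 only)
Why: Yamaguchi-type mixed-anhydride esterification run without a nucleophilic catalyst is the established way to transfer an angeloyl group without Z-to-E isomerisation, and only the secondary C3 hydroxyl reacts because the tertiary C4 hydroxyl is too hindered.

Step 16
Reactants: 26 3α-angeloyloxy-4α-hydroxyeudesm-7(11)-en-8-one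
Product: 27 4α-acetoxy-3α-angeloyloxyeudesm-7(11)-en-8-one
Conditions: Ac2O (5 equiv), Sc(OTf)3 (5 mol%), MeCN, −20 to 0 °C
Reagents that add atoms: acetic anhydride CC(=O)OC(C)=O
Why: Lewis-acid-catalysed acetylation is fast enough for tertiary alcohols at low temperature, avoids the basic conditions under which the angeloyl group could migrate from O3 to O4 or isomerise, and meets no second tertiary hydroxyl because C11 is still an alkene carbon.

Step 17
Reactants: 27 4α-acetoxy-3α-angeloyloxyeudesm-7(11)-en-8-one
Product: 29 3α-angeloyloxy-4α-acetoxy-11-hydroxyeudesm-6-en-8-one (CNP0351454.1), via C11 hydroperoxide 28 (not isolated)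
Conditions: O2, 5,10,15,20-tetraphenylporphyrin (1 mol%), visible light (>500 nm), CH2Cl2, −10 °C; then PPh3 (1.2 equiv), 0 °C
Reagents that add atoms: dioxygen O=O
Why: Schenck ene reaction followed by phosphine reduction, in which singlet oxygen attacks s-cis α,β-unsaturated ketones with abstraction from the alkyl group geminal to the carbonyl, so that oxygen lands on C11, the axial 6β-H is lost and the double bond moves to C6=C7; the s-trans enone formed and the electron-poor angelate react far more slowly, and no stereocentre is made or disturbed.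

**Compound list**
1 | 5-hexyn-1-ol | OCCCCC#C | starting material
2 | acetyl chloride | CC(=O)Cl | starting material
3 | dimethylaluminium (E)-6-(dimethylalumanyl)-5-methylhex-5-en-1-olate | C[Al](C)OCCCC/C(C)=C/[Al](C)C | intermediate
4 | (E)-5-methyl-7-oxooct-5-en-1-yl acetate | CC(=O)OCCCC/C(C)=C/C(C)=O | intermediate
5 | (E)-7-[(tert-butyldimethylsilyl)oxy]-5-methylocta-5,7-dien-1-yl acetate | CC(=O)OCCCC/C(C)=C/C(=C)O[Si](C)(C)C(C)(C)C | intermediate
6 | (E)-7-[(tert-butyldimethylsilyl)oxy]-5-methylocta-5,7-dien-1-ol | OCCCC/C(C)=C/C(=C)O[Si](C)(C)C(C)(C)C | intermediate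
7 | (E)-7-[(tert-butyldimethylsilyl)oxy]-5-methylocta-5,7-dienal | O=CCCC/C(C)=C/C(=C)O[Si](C)(C)C(C)(C)C | intermediate
8 | vinylmagnesium bromide | C=C[Mg]Br | starting material
9 | (E)-9-[(tert-butyldimethylsilyl)oxy]-7-methyldeca-1,7,9-trien-3-ol, racemic at C3 | C=CC(O)CCC/C(C)=C/C(=C)O[Si](C)(C)C(C)(C)C | intermediate
10 | (E)-9-[(tert-butyldimethylsilyl)oxy]-7-methyldeca-1,7,9-trien-3-one | C=CC(=O)CCC/C(C)=C/C(=C)O[Si](C)(C)C(C)(C)C | intermediate
11 | (4aR,8aS)-6-[(tert-butyldimethylsilyl)oxy]-4a-methyl-3,4,4a,7,8,8a-hexahydronaphthalen-1(2H)-one, cis-fused (H5 and C10 methyl both β) | O=C1CCC[C@]2(C)C=C(O[Si](C)(C)C(C)(C)C)CC[C@@H]21 | intermediate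
12 | (4aR,8aR)-6-[(tert-butyldimethylsilyl)oxy]-4a-methyl-3,4,4a,7,8,8a-hexahydronaphthalen-1(2H)-one, trans-fused (5α-H, 10β-methyl) | O=C1CCC[C@]2(C)C=C(O[Si](C)(C)C(C)(C)C)CC[C@H]21 | intermediate
13 | lithium C3=C4 enolate of 12 | [Li]OC1=CCC[C@]2(C)C=C(O[Si](C)(C)C(C)(C)C)CC[C@H]21 | intermediate
14 | (4aR,8aR)-6-[(tert-butyldimethylsilyl)oxy]-4a-methyl-3,4,4a,7,8,8a-hexahydronaphthalen-1-yl trifluoromethanesulfonate | O=S(=O)(OC1=CCC[C@]2(C)C=C(O[Si](C)(C)C(C)(C)C)CC[C@H]21)C(F)(F)F | intermediate
15 | 8-[(tert-butyldimethylsilyl)oxy]-11,12,13-trinoreudesma-3,8-diene (5α-H, 10β-methyl) | CC1=CCC[C@]2(C)C=C(O[Si](C)(C)C(C)(C)C)CC[C@H]21 | intermediate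
16 | (4aR,8aR)-5,8a-dimethyl-3,4,4a,7,8,8a-hexahydronaphthalen-2(1H)-one (11,12,13-trinoreudesm-3-en-8-one) | CC1=CCC[C@]2(C)CC(=O)CC[C@H]21 | intermediate
17 | acetone | CC(C)=O | starting material
18 | lithium C7=C8 enolate of 16 | CC1=CCC[C@]2(C)CC(O[Li])=CC[C@H]21 | intermediate
19 | chlorozinc C7=C8 enolate of 16 | CC1=CCC[C@]2(C)CC(O[Zn]Cl)=CC[C@H]21 | intermediate
20 | 11-hydroxyeudesm-3-en-8-one, (3R,4aR,8aR)-3-(2-hydroxypropan-2-yl)-5,8a-dimethyl-3,4,4a,7,8,8a-hexahydronaphthalen-2(1H)-one | CC1=CCC[C@]2(C)CC(=O)[C@@H](C(C)(C)O)C[C@H]21 | intermediate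
21 | C11 methanesulfonate of 20 | CC1=CCC[C@]2(C)CC(=O)[C@@H](C(C)(C)OS(C)(=O)=O)C[C@H]21 | intermediate
22 | eudesma-3,7(11)-dien-8-one, (4aR,8aR) | CC1=CCC[C@]2(C)CC(=O)C(=C(C)C)C[C@H]21 | intermediate
23 | 3α,4α-dihydroxyeudesm-7(11)-en-8-one, (4aR,5S,6R,8aR) | O[C@@H]1CC[C@]2(C)CC(=O)C(=C(C)C)C[C@H]2[C@]1(C)O | intermediate
24 | angelic acid, (Z)-2-methylbut-2-enoic acid | C/C=C(/C)C(=O)O | starting material
25 | angelic 2,4,6-trichlorobenzoic anhydride | C/C=C(/C)C(=O)OC(=O)c1c(Cl)cc(Cl)cc1Cl | intermediate
26 | 3α-angeloyloxy-4α-hydroxyeudesm-7(11)-en-8-one | C/C=C(/C)C(=O)O[C@@H]1CC[C@]2(C)CC(=O)C(=C(C)C)C[C@H]2[C@]1(C)O | intermediate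
27 | 4α-acetoxy-3α-angeloyloxyeudesm-7(11)-en-8-one | C/C=C(/C)C(=O)O[C@@H]1CC[C@]2(C)CC(=O)C(=C(C)C)C[C@H]2[C@]1(C)OC(C)=O | intermediate
28 | 4α-acetoxy-3α-angeloyloxy-11-hydroperoxyeudesm-6-en-8-one | C/C=C(/C)C(=O)O[C@@H]1CC[C@]2(C)CC(=O)C(C(C)(C)OO)=C[C@H]2[C@]1(C)OC(C)=O | intermediate
29 | (1S,2R,4aR,8aR)-1-acetoxy-7-(2-hydroxypropan-2-yl)-1,4a-dimethyl-6-oxo-1,2,3,4,4a,5,6,8a-octahydronaphthalen-2-yl (Z)-2-methylbut-2-enoate | C/C=C(/C)C(=O)O[C@@H]1CC[C@]2(C)CC(=O)C(C(C)(C)O)=C[C@H]2[C@]1(C)OC(C)=O | target

Total step count: 17. Longest linear sequence: 17 steps, from 5-hexyn-1-ol (1).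

**Steps most likely to fail**

1. **Step 7.**
   - What may go wrong: enantioface discrimination may be weak, because the tether holds the enone s-cis and outside the usual catalyst binding mode. Silyl transfer from the dienol ether to triflimide may release an achiral silyl Lewis acid that runs a racemic cycle. The diene may be protodesilylated. Bond formation at the methyl-bearing diene terminus may be slow enough for the uncatalysed reaction to compete.
   - Fallback (known chemistry): setting out from 10, the cyclisation is promoted by the achiral Lewis acid Et2AlCl (CH2Cl2, −78 °C), the established way to close 1,7,9-decatrien-3-ones. It gives 11 together with its mirror image, the (4aS,8aR)-cis adduct F1. DBU equilibration as in step 8 then gives 12 together with the (4aS,8aS)-trans ketone F2. The racemate is resolved by preparative chromatography on a polysaccharide chiral stationary phase, and the route is rejoined at 12.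

2. **Step 8.**
   - What may go wrong: the thermodynamic bias may be too small. The angular methyl narrows the gap between cis and trans fusion, and the sp2 carbons C8 and C9 may narrow it further, so the equilibrium may deliver too little trans ketone per pass.
   - Fallback: C5 is set kinetically instead of thermodynamically. Setting out from 11 (or the 11/12 mixture), thermodynamic silylation (TMSOTf, Et3N, CH2Cl2, rt) gives the tetrasubstituted C4=C5 trimethylsilyl enol ether F3. Saegusa–Ito dehydrogenation with Pd(OAc)2 in MeCN gives the C5=C6 enone F4; the more labile TMS enol ether reacts, and the TBS enol ether has no β-hydrogen on C10 to lose. Hydrogenation (H2, Pd/C, EtOAc) should add to the α face, away from the adjacent C10 methyl, under neutral conditions. The route is rejoined at 12.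

3. **Step 17.**
   - What may go wrong: hydrogen may be abstracted from the C12/C13 methyl groups with oxygen delivered to C7. Access to the 6β-H may be hindered by the two syn-axial methyl groups. The angelate double bond may be oxidised on long irradiation.
   - Fallback: the pericyclic oxygenation is replaced by an ionic two-stage sequence. Setting out from 27, hydroxyselenenylation (N-(phenylseleno)phthalimide, H2O, catalytic camphorsulfonic acid, CH2Cl2) places selenium on the α-carbon C7 and water on the tertiary C11, to give the 7α-phenylseleno-11-hydroxy ketone F5. Oxidation (H2O2, pyridine, 0 °C) gives the selenoxide F6. Its syn elimination can only run toward C6, since C11 bears no hydrogen, and it ends directly at 29.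

**Further compounds**
F1 | step 7 | (4aS,8aR)-6-[(tert-butyldimethylsilyl)oxy]-4a-methyl-3,4,4a,7,8,8a-hexahydronaphthalen-1(2H)-one (mirror image of 11) | O=C1CCC[C@@]2(C)C=C(O[Si](C)(C)C(C)(C)C)CC[C@H]21
F2 | step 7 | (4aS,8aS)-6-[(tert-butyldimethylsilyl)oxy]-4a-methyl-3,4,4a,7,8,8a-hexahydronaphthalen-1(2H)-one (mirror image of 12) | O=C1CCC[C@@]2(C)C=C(O[Si](C)(C)C(C)(C)C)CC[C@@H]21
F3 | step 8 | (4aR)-6-[(tert-butyldimethylsilyl)oxy]-4a-methyl-1-[(trimethylsilyl)oxy]-2,3,4,4a,7,8-hexahydronaphthalene | C[Si](C)(C)OC=1CCC[C@]2(C)C=C(O[Si](C)(C)C(C)(C)C)CCC2=1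
F4 | step 8 | (4aR)-6-[(tert-butyldimethylsilyl)oxy]-4a-methyl-3,4,4a,7-tetrahydronaphthalen-1(2H)-one | O=C1CCC[C@]2(C)C=C(O[Si](C)(C)C(C)(C)C)CC=C21
F5 | step 17 | 4α-acetoxy-3α-angeloyloxy-11-hydroxy-7α-(phenylselanyl)eudesman-8-one | C/C=C(/C)C(=O)O[C@@H]1CC[C@]2(C)CC(=O)[C@@]([Se]c3ccccc3)(C(C)(C)O)C[C@H]2[C@]1(C)OC(C)=O
F6 | step 17 | selenoxide of F5 | C/C=C(/C)C(=O)O[C@@H]1CC[C@]2(C)CC(=O)[C@@]([Se](=O)c3ccccc3)(C(C)(C)O)C[C@H]2[C@]1(C)OC(C)=O
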